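**Retrosynthetic overview**
- The target comes from its C15 silyl ether by desilylation; the C8 methacrylate is installed by Mitsunobu inversion of a macrocyclic 8S alcohol.
- The ten-membered carbocycle (third ring) is closed by ring-closing metathesis, forming the Z C4=C5 alkene.
- The C7–C8 bond and the α-methylene-γ-lactone come from a zinc Barbier coupling of a furanone aldehyde with (R)-3-(bromomethyl)-5-vinylbutenolide. This butenolide is the second ring, made from acrolein and a propargyl silyl ether by asymmetric alkynylation, trans-hydroalumination/iodination and carbonylative lactonisation.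
- The 3(2H)-furanone with the C10 quaternary centre and the C8 aldehyde (first ring) comes from the key step: singlet-oxygen dearomatisation of a 2-(β-ketoalkyl)-3-methylfuran, then enantioselective oxa-Michael closure.
- The furyl ketone comes from Eschenmoser–Claisen rearrangement of furan-3-ylmethanol followed by alkenyllithium acylation.

Numbering: germacranolide numbering of the target is used throughout (C1 ketone, C2=C3 furanone alkene, C4(C15H2OH)=C5, C6 lactone O–CH, C7, C8 ester O–CH, C9 CH2, C10 quaternary with C14 methyl, C11=C13H2, C12 lactone C=O). The target is 4Z,6R,7R,8R,10S.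

Assumption: the facial sense of catalytic asymmetric step 5 follows the model named there; if it proves reversed, the antipodal catalyst is used with no other change. Step 4 uses the amine enantiomer that furnishes the drawn configuration.

Step 1
Reactants: 1 furan-3-ylmethanol; 2 1,1-dimethoxy-N,N-dimethylethanamine (N,N-dimethylacetamide dimethyl acetal)
Product: 5 N,N-dimethyl-2-(3-methylfuran-2-yl)acetamide, via ketene N,O-acetal 3 (not isolated), via methylidene-dihydrofuran amide 4 (not isolated)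
Conditions: 2 (3 equiv), xylenes, 140 °C, MeOH distilled off
Reagents that add atoms: none
Why: Eschenmoser–Claisen rearrangement: acetal exchange gives 3, whose [3,3] shift across the furan C2=C3 bond transiently dearomatises the ring (4), and a 1,3-hydrogen shift restores the furan with the acetamide at C2 and the new methyl at C3, regiospecifically and with no stereocentre.

Step 2
Reactants: 6 2-bromoprop-2-en-1-ol
Product: 7 [(2-bromoprop-2-en-1-yl)oxy](tert-butyl)dimethylsilane
Conditions: TBSCl, imidazole, CH2Cl2, 0 °C to rt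
Reagents that add atoms: tert-butyldimethylsilyl chloride (TBSCl), C[Si](C)(Cl)C(C)(C)C
Why: Standard silyl ether protection of a primary allylic alcohol masks the future C15 hydroxyl.

Step 3
Reactants: 7 [(2-bromoprop-2-en-1-yl)oxy](tert-butyl)dimethylsilane; 5 N,N-dimethyl-2-(3-methylfuran-2-yl)acetamide
Product: 10 3-{[(tert-butyldimethylsilyl)oxy]methyl}-1-(3-methylfuran-2-yl)but-3-en-2-one, via alkenyllithium 8 (not isolated), via lithium hemiaminal alkoxide 9 (not isolated)
Conditions: 7, t-BuLi (2.05 equiv), Et2O, −78 °C; then 5, THF, −78 to −40 °C; H2O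
Reagents that add atoms: none
Why: Bromine–lithium exchange gives 8, which adds once to the tertiary amide because the tetrahedral adduct 9 survives until work-up (ketone synthesis from an amide and an organolithium), the low temperature limiting enolisation of the furylacetamide.

Step 4
Reactants: 10 3-{[(tert-butyldimethylsilyl)oxy]methyl}-1-(3-methylfuran-2-yl)but-3-en-2-one
Product: 13 2-[(2S)-5-{3-[(tert-butyldimethylsilyl)oxy]prop-1-en-2-yl}-2-methyl-3-oxo-2,3-dihydrofuran-2-yl]acetaldehyde, via furan endoperoxide 11 (not isolated), via Z-keto-enal 12 (not isolated)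
Conditions: O2, methylene blue (1 mol %), visible light, CH2Cl2, −78 °C; Me2S (2 equiv), −78 to −20 °C; α,α-diphenylprolinol trimethylsilyl ether (20 mol %, enantiomer giving 10S), PhCO2H (20 mol %), −20 °C; used at once in step 9
Reagents that add atoms: dioxygen, O=O
Why: Proposed new method: [4+2] addition of singlet oxygen to the electron-rich furan gives endoperoxide 11, Me2S reduces it to the Z-keto-enal 12, and the chiral secondary amine turns the enal into an iminium ion (E/Z-equilibrating through the dienamine of the C14 methyl) whose β-carbon C10 is attacked 5-exo by the enol oxygen of the C1/C3 diketone from the face opposite the diphenyl(silyloxy)methyl group, so the appropriate amine enantiomer should set the quaternary C10 as S while unmasking the C8 aldehyde; the closest known reactions are the singlet-oxygen photooxygenation/oxa-Michael cascade of 2-(β-ketoalkyl)furans to racemic 3(2H)-furanones and iminium-catalysed oxa-Michael additions to β,β-disubstituted enals.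

Step 5
Reactants: 14 tert-butyldimethyl(prop-2-yn-1-yloxy)silane; 15 prop-2-enal (acrolein)
Product: 17 (3R)-6-[(tert-butyldimethylsilyl)oxy]hex-1-en-4-yn-3-ol, via alkynyl(methyl)zinc 16 (not isolated)
Conditions: Me2Zn (3 equiv), (S,S)-ProPhenol (10 mol %), Ph3P=O (20 mol %), toluene, 0 °C
Reagents that add atoms: none
Why: Catalytic asymmetric alkynylation of an aldehyde: 16 adds to the Si face of acrolein inside the chiral catalyst formed from Me2Zn and ProPhenol, which sets the C6 carbinol as R.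

Step 6
Reactants: 17 (3R)-6-[(tert-butyldimethylsilyl)oxy]hex-1-en-4-yn-3-ol
Product: 19 (3R,4Z)-6-[(tert-butyldimethylsilyl)oxy]-5-iodohexa-1,4-dien-3-ol, via cyclic alkenylalanate 18 (not isolated)
Conditions: NaAlH2(OCH2CH2OMe)2 (1.6 equiv), THF, 0 °C; then I2, −78 °C
Reagents that add atoms: iodine, II
Why: Hydroxyl-directed trans-hydroalumination of the propargylic alcohol puts aluminium on the distal alkyne carbon (18), and iodinolysis with retention gives the Z-iodoalkene with iodine cis to the carbinol carbon, C6 being untouched.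

Step 7
Reactants: 19 (3R,4Z)-6-[(tert-butyldimethylsilyl)oxy]-5-iodohexa-1,4-dien-3-ol
Product: 20 (5R)-3-{[(tert-butyldimethylsilyl)oxy]methyl}-5-ethenylfuran-2(5H)-one
Conditions: CO (1 atm), PdCl2(PPh3)2 (5 mol %), NaHCO3, THF, 40 °C
Reagents that add atoms: carbon monoxide, [C-]#[O+]
Why: Palladium-catalysed carbonylative lactonisation: oxidative addition, CO insertion and capture of the acylpalladium by the cis hydroxyl close the butenolide, the weak base leaving the γ-stereocentre intact.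

Step 8
Reactants: 20 (5R)-3-{[(tert-butyldimethylsilyl)oxy]methyl}-5-ethenylfuran-2(5H)-one
Product: 21 (5R)-3-(bromomethyl)-5-ethenylfuran-2(5H)-one
Conditions: Ph3PBr2 (1.2 equiv), CH2Cl2, 0 °C to rt
Reagents that add atoms: dibromotriphenylphosphorane, BrP(Br)(c1ccccc1)(c1ccccc1)c1ccccc1
Why: Ph3PBr2 converts a primary allylic silyl ether directly into the bromide (Appel-type silyl ether to bromide exchange) without touching C6.

Step 9
Reactants: 13 2-[(2S)-5-{3-[(tert-butyldimethylsilyl)oxy]prop-1-en-2-yl}-2-methyl-3-oxo-2,3-dihydrofuran-2-yl]acetaldehyde; 21 (5R)-3-(bromomethyl)-5-ethenylfuran-2(5H)-one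
Product: 23 (2S)-2-{(2S)-2-hydroxy-2-[(2R,3R)-2-ethenyl-4-methylidene-5-oxooxolan-3-yl]ethyl}-5-{3-[(tert-butyldimethylsilyl)oxy]prop-1-en-2-yl}-2-methylfuran-3(2H)-one (6R,7R,8S,10S), via allylzinc bromide 22 (not isolated)
Conditions: 21 (1.5 equiv), Zn dust, THF/sat. aq NH4Cl, 0 °C to rt
Reagents that add atoms: none
Why: Zinc Barbier allylation: 22 attacks the aldehyde through C7 in a Zimmerman–Traxler chair on the butenolide face anti to the C6 vinyl group, which gives the 6,7-trans α-methylene lactone (7R) and the 7,8-anti alcohol (8S).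

Step 10
Reactants: 23 the (6R,7R,8S,10S) Barbier adduct
Product: 24 (4Z,6R,7R,8S,10S)-15-[(tert-butyldimethylsilyl)oxy]-8-hydroxy-1-oxo-3,10-epoxygermacra-2,4,11(13)-trien-12,6-olide
Conditions: second-generation Grubbs catalyst RuCl2(=CHPh)(PCy3)(H2IMes) (15 mol %), toluene (0.5 mM), 80 °C
Reagents that add atoms: none
Why: Ring-closing metathesis: ruthenium loads on the C6 vinyl group and closes onto the 1,1-disubstituted C4 methylene, and the furanone-bridged medium ring can only hold the Z alkene (C3 and C6 cis), with no stereocentre changed.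

Step 11
Reactants: 24 the 8S macrocyclic alcohol; 25 2-methylprop-2-enoic acid (methacrylic acid)
Product: 27 (4Z,6R,7R,8R,10S)-15-[(tert-butyldimethylsilyl)oxy]-8-(methacryloyloxy)-1-oxo-3,10-epoxygermacra-2,4,11(13)-trien-12,6-olide, via alkoxyphosphonium methacrylate 26 (not isolated)
Conditions: 25 (3 equiv), PPh3/DIAD (premixed), toluene, 0 °C to rt
Reagents that add atoms: none
Why: Mitsunobu esterification: the 8S alcohol is activated as 26 and displaced by methacrylate in an SN2 step, which inverts C8 to the required 8R ester.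

Step 12
Reactants: 27 the 15-O-silyl methacrylate
Product: 28 (4Z,6R,7R,8R,10S)-15-hydroxy-8-(methacryloyloxy)-1-oxo-3,10-epoxygermacra-2,4,11(13)-trien-12,6-olide (CNP0180483.4)
Conditions: HF·pyridine, THF/pyridine, 0 °C
Reagents that add atoms: none
Why: Buffered fluoride desilylation frees the C15 alcohol without conjugate addition to the methacrylate or the α-methylene lactone.

**Compound list**
1 | furan-3-ylmethanol | OCc1ccoc1 | starting material
2 | 1,1-dimethoxy-N,N-dimethylethanamine | CC(OC)(OC)N(C)C | starting material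
3 | 1-(furan-3-ylmethoxy)-N,N-dimethylethenamine (ketene N,O-acetal) | C=C(OCc1ccoc1)N(C)C | intermediate
4 | N,N-dimethyl-2-(3-methylidene-2,3-dihydrofuran-2-yl)acetamide (racemic) | C=C1C=COC1CC(=O)N(C)C | intermediate
5 | N,N-dimethyl-2-(3-methylfuran-2-yl)acetamide | Cc1ccoc1CC(=O)N(C)C | intermediate
6 | 2-bromoprop-2-en-1-ol | OCC(Br)=C | starting material
7 | [(2-bromoprop-2-en-1-yl)oxy](tert-butyl)dimethylsilane | C=C(Br)CO[Si](C)(C)C(C)(C)C | intermediate
8 | {3-[(tert-butyldimethylsilyl)oxy]prop-1-en-2-yl}lithium | [Li]C(=C)CO[Si](C)(C)C(C)(C)C | intermediate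
9 | lithium 1-(dimethylamino)-1-[(3-methylfuran-2-yl)methyl]-2-{[(tert-butyldimethylsilyl)oxy]methyl}prop-2-en-1-olate (racemic) | Cc1ccoc1CC([O-])(N(C)C)C(=C)CO[Si](C)(C)C(C)(C)C.[Li+] | intermediate
10 | 3-{[(tert-butyldimethylsilyl)oxy]methyl}-1-(3-methylfuran-2-yl)but-3-en-2-one | Cc1ccoc1CC(=O)C(=C)CO[Si](C)(C)C(C)(C)C | intermediate
11 | 3-{[(tert-butyldimethylsilyl)oxy]methyl}-1-(6-methyl-2,3,7-trioxabicyclo[2.2.1]hept-5-en-1-yl)but-3-en-2-one (racemic) | CC1=CC2OOC1(CC(=O)C(=C)CO[Si](C)(C)C(C)(C)C)O2 | intermediate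
12 | (2Z)-7-{[(tert-butyldimethylsilyl)oxy]methyl}-3-methyl-4,6-dioxoocta-2,7-dienal | O=C/C=C(C)\C(=O)CC(=O)C(=C)CO[Si](C)(C)C(C)(C)C | intermediate
13 | 2-[(2S)-5-{3-[(tert-butyldimethylsilyl)oxy]prop-1-en-2-yl}-2-methyl-3-oxo-2,3-dihydrofuran-2-yl]acetaldehyde | O=CC[C@]1(C)OC(C(=C)CO[Si](C)(C)C(C)(C)C)=CC1=O | intermediate
14 | tert-butyldimethyl(prop-2-yn-1-yloxy)silane | C#CCO[Si](C)(C)C(C)(C)C | starting material
15 | prop-2-enal (acrolein) | C=CC=O | starting material
16 | methyl{3-[(tert-butyldimethylsilyl)oxy]prop-1-yn-1-yl}zinc | C[Zn]C#CCO[Si](C)(C)C(C)(C)C | intermediate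
17 | (3R)-6-[(tert-butyldimethylsilyl)oxy]hex-1-en-4-yn-3-ol | C=C[C@@H](O)C#CCO[Si](C)(C)C(C)(C)C | intermediate
18 | sodium (5R)-3-{[(tert-butyldimethylsilyl)oxy]methyl}-5-ethenyl-2,2-bis(2-methoxyethoxy)-2,5-dihydro-1,2-oxaluminol-2-uide (cyclic alkenylalanate) | C=C[C@H]1O[Al-](OCCOC)(OCCOC)C(CO[Si](C)(C)C(C)(C)C)=C1.[Na+] | intermediate
19 | (3R,4Z)-6-[(tert-butyldimethylsilyl)oxy]-5-iodohexa-1,4-dien-3-ol | C=C[C@@H](O)/C=C(\I)CO[Si](C)(C)C(C)(C)C | intermediate
20 | (5R)-3-{[(tert-butyldimethylsilyl)oxy]methyl}-5-ethenylfuran-2(5H)-one | C=C[C@H]1OC(=O)C(CO[Si](C)(C)C(C)(C)C)=C1 | intermediate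
21 | (5R)-3-(bromomethyl)-5-ethenylfuran-2(5H)-one | C=C[C@H]1OC(=O)C(CBr)=C1 | intermediate
22 | {[(5R)-5-ethenyl-2-oxo-2,5-dihydrofuran-3-yl]methyl}zinc bromide | Br[Zn]CC1=C[C@@H](C=C)OC1=O | intermediate
23 | (2S)-2-{(2S)-2-hydroxy-2-[(2R,3R)-2-ethenyl-4-methylidene-5-oxooxolan-3-yl]ethyl}-5-{3-[(tert-butyldimethylsilyl)oxy]prop-1-en-2-yl}-2-methylfuran-3(2H)-one | O[C@@H](C[C@]1(C)OC(C(=C)CO[Si](C)(C)C(C)(C)C)=CC1=O)[C@H]1C(=C)C(=O)O[C@@H]1C=C | intermediate
24 | (4Z,6R,7R,8S,10S)-15-[(tert-butyldimethylsilyl)oxy]-8-hydroxy-1-oxo-3,10-epoxygermacra-2,4,11(13)-trien-12,6-olide | O[C@H]1C[C@]2(C)OC(=CC2=O)/C(CO[Si](C)(C)C(C)(C)C)=C\[C@H]2OC(=O)C(=C)[C@@H]21 | intermediate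
25 | 2-methylprop-2-enoic acid (methacrylic acid) | C=C(C)C(=O)O | starting material
26 | [(8S)-O8-triphenylphosphonio derivative of 24] methacrylate (alkoxyphosphonium salt) | C=C(C)C(=O)[O-].c1ccccc1[P+](c1ccccc1)(c1ccccc1)O[C@H]1C[C@]2(C)OC(=CC2=O)/C(CO[Si](C)(C)C(C)(C)C)=C\[C@H]2OC(=O)C(=C)[C@@H]21 | intermediate
27 | (4Z,6R,7R,8R,10S)-15-[(tert-butyldimethylsilyl)oxy]-8-(methacryloyloxy)-1-oxo-3,10-epoxygermacra-2,4,11(13)-trien-12,6-olide | C=C(C)C(=O)O[C@@H]1C[C@]2(C)OC(=CC2=O)/C(CO[Si](C)(C)C(C)(C)C)=C\[C@H]2OC(=O)C(=C)[C@@H]21 | intermediate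
28 | (4Z,6R,7R,8R,10S)-15-hydroxy-8-(methacryloyloxy)-1-oxo-3,10-epoxygermacra-2,4,11(13)-trien-12,6-olide | C=C(C)C(=O)O[C@@H]1C[C@]2(C)OC(=CC2=O)/C(CO)=C\[C@H]2OC(=O)C(=C)[C@@H]21 | target

**Step count**
Total: 12 steps. Longest linear sequence: 8 steps (5, 6, 7, 8, 9, 10, 11, 12); the furan branch (1, 3, 4, with 2 feeding 3) joins at step 9.

**Three steps most likely to fail**

Step 4. The oxa-Michael closure has a racemic background reaction, and the β-alkoxy aldehyde can lose ee by retro-oxa-Michael. The enol may also close 6-endo onto C9 or onto the C4 methylene, or C2 may add to the aldehyde. The fallback sets out from 10 and comes back at 23. Compound 10 is photooxygenated and reduced as before (through 11 and 12), but the furanone is closed with Et3N instead of the chiral amine, which gives the racemic 2-[5-{3-[(tert-butyldimethylsilyl)oxy]prop-1-en-2-yl}-2-methyl-3-oxo-2,3-dihydrofuran-2-yl]acetaldehyde F1. Coupling F1 with enantiopure 21 under the step 9 conditions gives 23 together with its C10 epimer, the (6R,7R,8S,10R) adduct F2. The two are diastereomers and are separated on silica, so C10 is secured by separation against the C6 centre instead of by asymmetric catalysis, at the cost of half the material.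

Step 10. A strained ten-membered ring must form on an electron-poor 1,1-disubstituted alkene, and dimerisation can win. The fallback sets out from 5, 14 and 15 and comes back at 24; it puts C4=C5 in place first and closes the ring at C7–C8 by an intramolecular Barbier reaction.
- Alkynylation of 15 with 14 as in step 5, but with (R,R)-ProPhenol, gives (3S)-6-[(tert-butyldimethylsilyl)oxy]hex-1-en-4-yn-3-ol F3. Here the alkyne becomes C4/C5 and the vinyl group C7, so the 3S series is needed.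
- NaAlH2(OCH2CH2OMe)2 gives the cyclic alkenylalanate F4, and I2 converts it into the (3S,4Z)-iodo dienol F5.
- Et3SiCl/imidazole gives the triethylsilyl ether F6.
- t-BuLi gives the alkenyllithium F7, which adds to amide 5 through the lithium hemiaminal alkoxide F8 to give the (3Z,5S)-dienone F9.
- The step 4 conditions take F9 through the endoperoxide F10 and the Z-keto-enal F11 to the (S)-furanone aldehyde F12.
- PPTS in MeOH removes the triethylsilyl group to give the allylic alcohol F13.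
- 2-(Bromomethyl)acrylic acid and DCC give the ester F14.
- RuCl2(=CHPh)(PCy3)(H2IMes) closes the five-membered ring to the bromomethyl butenolide aldehyde F15.
- Zn dust in THF/aq NH4Cl at 1 mM forms the allylzinc bromide F16, which adds to the tethered aldehyde anti to the C5 substituent. This is expected to give 24, though the sense at C7/C8 in the macrocyclic transition state is less certain than in step 9.

Step 11. SN2 at the hindered C8 of the macrocycle may be slow, and elimination or participation by the lactone carbonyl can compete. The fallback sets out from 13 and 21 and comes back at 27; it makes the 8R alcohol directly so that no inversion is needed. Compound 21 is converted with Bu3SnSnBu3 and Pd2(dba)3 into the (5R)-3-[(tributylstannyl)methyl]-5-ethenylfuran-2(5H)-one F17. BF3·OEt2 at −78 °C adds F17 to 13 through an open transition state, again anti to the C6 vinyl group, which gives the 7,8-syn (8R) adduct F18. Ring-closing metathesis as in step 10 gives the 8R macrocyclic alcohol F19. Methacrylic anhydride with DMAP esterifies F19 with retention and gives 27.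

**Further compounds**
F1 | step 4 | racemic 2-[5-{3-[(tert-butyldimethylsilyl)oxy]prop-1-en-2-yl}-2-methyl-3-oxo-2,3-dihydrofuran-2-yl]acetaldehyde | O=CCC1(C)OC(C(=C)CO[Si](C)(C)C(C)(C)C)=CC1=O
F2 | step 4 | (2R)-2-{(2S)-2-hydroxy-2-[(2R,3R)-2-ethenyl-4-methylidene-5-oxooxolan-3-yl]ethyl}-5-{3-[(tert-butyldimethylsilyl)oxy]prop-1-en-2-yl}-2-methylfuran-3(2H)-one (C10 epimer of 23) | O[C@@H](C[C@@]1(C)OC(C(=C)CO[Si](C)(C)C(C)(C)C)=CC1=O)[C@H]1C(=C)C(=O)O[C@@H]1C=C
F3 | step 10 | (3S)-6-[(tert-butyldimethylsilyl)oxy]hex-1-en-4-yn-3-ol | C=C[C@H](O)C#CCO[Si](C)(C)C(C)(C)C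
F4 | step 10 | sodium (5S)-3-{[(tert-butyldimethylsilyl)oxy]methyl}-5-ethenyl-2,2-bis(2-methoxyethoxy)-2,5-dihydro-1,2-oxaluminol-2-uide | C=C[C@@H]1O[Al-](OCCOC)(OCCOC)C(CO[Si](C)(C)C(C)(C)C)=C1.[Na+]
F5 | step 10 | (3S,4Z)-6-[(tert-butyldimethylsilyl)oxy]-5-iodohexa-1,4-dien-3-ol | C=C[C@H](O)/C=C(\I)CO[Si](C)(C)C(C)(C)C
F6 | step 10 | triethylsilyl ether of F5 | C=C[C@H](O[Si](CC)(CC)CC)/C=C(\I)CO[Si](C)(C)C(C)(C)C
F7 | step 10 | alkenyllithium from F6 (lithium in place of iodine, same geometry) | [Li]/C(CO[Si](C)(C)C(C)(C)C)=C\[C@@H](O[Si](CC)(CC)CC)C=C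
F8 | step 10 | lithium hemiaminal alkoxide from F7 and 5 | Cc1ccoc1CC([O-])(N(C)C)/C(CO[Si](C)(C)C(C)(C)C)=C\[C@@H](O[Si](CC)(CC)CC)C=C.[Li+]
F9 | step 10 | (3Z,5S)-3-{[(tert-butyldimethylsilyl)oxy]methyl}-1-(3-methylfuran-2-yl)-5-[(triethylsilyl)oxy]hepta-3,6-dien-2-one | Cc1ccoc1CC(=O)/C(CO[Si](C)(C)C(C)(C)C)=C\[C@@H](O[Si](CC)(CC)CC)C=C
F10 | step 10 | furan endoperoxide of F9 | CC1=CC2OOC1(CC(=O)/C(CO[Si](C)(C)C(C)(C)C)=C\[C@@H](O[Si](CC)(CC)CC)C=C)O2
F11 | step 10 | Z-keto-enal from F10 | O=C/C=C(C)\C(=O)CC(=O)/C(CO[Si](C)(C)C(C)(C)C)=C\[C@@H](O[Si](CC)(CC)CC)C=C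
F12 | step 10 | 2-[(2S)-5-{(2Z,4S)-1-[(tert-butyldimethylsilyl)oxy]-4-[(triethylsilyl)oxy]hexa-2,5-dien-2-yl}-2-methyl-3-oxo-2,3-dihydrofuran-2-yl]acetaldehyde | O=CC[C@]1(C)OC(/C(CO[Si](C)(C)C(C)(C)C)=C\[C@@H](O[Si](CC)(CC)CC)C=C)=CC1=O
F13 | step 10 | 2-[(2S)-5-{(2Z,4S)-1-[(tert-butyldimethylsilyl)oxy]-4-hydroxyhexa-2,5-dien-2-yl}-2-methyl-3-oxo-2,3-dihydrofuran-2-yl]acetaldehyde | O=CC[C@]1(C)OC(/C(CO[Si](C)(C)C(C)(C)C)=C\[C@@H](O)C=C)=CC1=O
F14 | step 10 | 2-(bromomethyl)acrylate ester of F13 | O=CC[C@]1(C)OC(/C(CO[Si](C)(C)C(C)(C)C)=C\[C@@H](OC(=O)C(=C)CBr)C=C)=CC1=O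
F15 | step 10 | 2-[(2S)-5-{(1Z)-1-[(2R)-4-(bromomethyl)-5-oxo-2,5-dihydrofuran-2-yl]-3-[(tert-butyldimethylsilyl)oxy]prop-1-en-2-yl}-2-methyl-3-oxo-2,3-dihydrofuran-2-yl]acetaldehyde | O=CC[C@]1(C)OC(/C(CO[Si](C)(C)C(C)(C)C)=C\[C@H]2OC(=O)C(CBr)=C2)=CC1=O
F16 | step 10 | allylzinc bromide from F15 | O=CC[C@]1(C)OC(/C(CO[Si](C)(C)C(C)(C)C)=C\[C@H]2OC(=O)C(C[Zn]Br)=C2)=CC1=O
F17 | step 11 | (5R)-3-[(tributylstannyl)methyl]-5-ethenylfuran-2(5H)-one | CCCC[Sn](CCCC)(CCCC)CC1=C[C@@H](C=C)OC1=O
F18 | step 11 | (2S)-2-{(2R)-2-hydroxy-2-[(2R,3R)-2-ethenyl-4-methylidene-5-oxooxolan-3-yl]ethyl}-5-{3-[(tert-butyldimethylsilyl)oxy]prop-1-en-2-yl}-2-methylfuran-3(2H)-one (C8 epimer of 23) | O[C@H](C[C@]1(C)OC(C(=C)CO[Si](C)(C)C(C)(C)C)=CC1=O)[C@H]1C(=C)C(=O)O[C@@H]1C=C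
F19 | step 11 | (4Z,6R,7R,8R,10S)-15-[(tert-butyldimethylsilyl)oxy]-8-hydroxy-1-oxo-3,10-epoxygermacra-2,4,11(13)-trien-12,6-olide (C8 epimer of 24) | O[C@@H]1C[C@]2(C)OC(=CC2=O)/C(CO[Si](C)(C)C(C)(C)C)=C\[C@H]2OC(=O)C(=C)[C@@H]21
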